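The five-membered α-methylene lactone ring is closed at its alkyl C–O bond. In germacrane numbering, the lactone oxygen on C6, the (4Z)-C4=C5 alkene and the C15 hydroxyl form a 1,4-dioxygenated 2-ene, the oxidation pattern of a 2-substituted 1,3-diene (C6=C5–C4=C15). A palladium-catalysed 1,4-acyloxy-lactonisation of the acyclic diene acid 22 therefore closes the lactone at O–C6, sets C6, fixes the alkene geometry and installs the C15 oxygen in one operation. C7 and C8 come from a catalyst-controlled syn-allylboration, C10 from (S)-2-methylglycidol, and the ten-membered carbocycle is closed afterwards at C2–C3 by a Nozaki–Hiyama–Kishi reaction.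

Key step: step 13

Remark: atom numbers are germacranolide numbers (C1=C2, C3 ketone, C4=C5 with C15 on C4, C6 lactone carbinol, C7, C8 ester carbinol, C9, C10 carbinol with methyl C14, C11=C13, C12 lactone carbonyl). TBS = tert-butyldimethylsilyl, TES = triethylsilyl, Bpin = 4,4,5,5-tetramethyl-1,3,2-dioxaborolan-2-yl. (S)-2-Methylglycidol, 2-bromoprop-2-en-1-ol and (R)-2-methylbutanoic acid are taken as commercially available.

Step 1
Reactants: 1 2-bromoprop-2-en-1-ol
Product: 2 tert-butyl[(2-bromoprop-2-en-1-yl)oxy]dimethylsilane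
Conditions: TBSCl, imidazole, DMF, 0 °C to rt
Reagents that add atoms: tert-butyldimethylsilyl chloride CC(C)(C)[Si](C)(C)Cl
Why: Silyl ether formation at the primary allylic alcohol should be clean and masks the future C3 oxygen through the base- and metal-mediated steps that follow.

Step 2
Reactants: 2 tert-butyl[(2-bromoprop-2-en-1-yl)oxy]dimethylsilane; 3 acrolein diethyl acetal (3,3-diethoxyprop-1-ene)
Product: 5 (2E)-4-[(TBS-oxy)methyl]penta-2,4-dienal, via diethyl acetal 4 (not isolated)
Conditions: Pd(OAc)2 (3 mol %), K2CO3, KCl, Bu4NOAc, DMF, 90 °C; then 0.5 M HCl, THF, 0 °C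
Reagents that add atoms: water O
Why: Heck reaction of the alkenyl bromide with the acrolein acetal should give the (E)-diene by syn-carbopalladation and syn-β-hydride elimination, and brief acid hydrolysis of the enal acetal then frees the aldehyde without loss of the silyl ether.

Step 3
Reactants: 5 (2E)-4-[(TBS-oxy)methyl]penta-2,4-dienal; 6 tert-butyl acrylate
Product: 8 tert-butyl (4E)-3-acetoxy-2-methylidene-6-[(TBS-oxy)methyl]hepta-4,6-dienoate (racemic), via Morita–Baylis–Hillman alcohol 7 (not isolated)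
Conditions: DABCO (1 equiv), 6 (5 equiv, neat), rt; then Ac2O, Et3N, DMAP (cat.), CH2Cl2, 0 °C
Reagents that add atoms: acetic anhydride CC(=O)OC(C)=O
Why: Morita–Baylis–Hillman reaction (amine-derived acrylate enolate adds 1,2 to the aldehyde) followed by acetylation in the same flask; the carbinol centre is racemic and is destroyed in step 4.

Step 4
Reactants: 8 tert-butyl (4E)-3-acetoxy-2-methylidene-6-[(TBS-oxy)methyl]hepta-4,6-dienoate
Product: 9 tert-butyl (2E,4E)-2-[(Bpin)methyl]-6-[(TBS-oxy)methyl]hepta-2,4,6-trienoate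
Conditions: B2pin2, CuCl (10 mol %), KOAc, DMF, rt
Reagents that add atoms: bis(pinacolato)diboron CC1(C)OB(OC1(C)C)B1OC(C)(C)C(C)(C)O1
Why: Copper-catalysed allylic borylation (Miyaura-type borylcopper addition to the acrylate terminus C13, then loss of acetate from C7) should give the primary allylboronate regiospecifically, with the dienyl group trans to the ester and cis to the CH2B group as the less strained trisubstituted alkene.

Step 5
Reactants: 10 (S)-2-methylglycidol
Product: 11 (2R)-2-methylpent-4-ene-1,2-diol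
Conditions: CH2=CHMgBr (2.5 equiv), CuI (10 mol %), THF, −40 to 0 °C
Reagents that add atoms: vinylmagnesium bromide C=C[Mg]Br
Why: Copper-catalysed Grignard opening of the epoxide at its unsubstituted carbon (SN2) leaves the quaternary carbinol stereocentre, the future C10, untouched.

Step 6
Reactants: 11 (2R)-2-methylpent-4-ene-1,2-diol
Product: 12 (2R)-2-methyl-1,2-bis(TES-oxy)pent-4-ene
Conditions: TESOTf (2.4 equiv), 2,6-lutidine, CH2Cl2, −78 to 0 °C
Reagents that add atoms: triethylsilyl triflate CC[Si](CC)(CC)OS(=O)(=O)C(F)(F)F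
Why: Exhaustive silylation with the silyl triflate protects the tertiary alcohol and turns the primary alcohol into a silyl ether that can be oxidised directly.

Step 7
Reactants: 12 (2R)-2-methyl-1,2-bis(TES-oxy)pent-4-ene
Product: 13 (2R)-2-methyl-2-(TES-oxy)pent-4-enal
Conditions: (COCl)2, DMSO, CH2Cl2, −78 to −40 °C; then Et3N, −78 °C to rt
Reagents that add atoms: none
Why: Under Swern conditions a primary triethylsilyl ether is converted directly into the aldehyde while the tertiary silyl ether is inert, and the quaternary α-carbon cannot epimerise.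

Step 8
Reactants: 13 (2R)-2-methyl-2-(TES-oxy)pent-4-enal
Product: 14 (1E,3R)-1-iodo-3-methyl-3-(TES-oxy)hexa-1,5-diene
Conditions: CrCl2 (6 equiv), CHI3 (2 equiv), THF–1,4-dioxane, 0 °C to rt
Reagents that add atoms: iodoform IC(I)I
Why: Takai olefination through the geminal dichromium species should give the (E)-iodoalkene, which is strongly favoured next to a quaternary carbon.

Step 9
Reactants: 14 (1E,3R)-1-iodo-3-methyl-3-(TES-oxy)hexa-1,5-diene
Product: 15 (3R,4E)-5-iodo-3-methyl-3-(TES-oxy)pent-4-enal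
Conditions: OsO4 (2 mol %), NaIO4, 2,6-lutidine, 1,4-dioxane–H2O, rt
Reagents that add atoms: osmium tetroxide O=[Os](=O)(=O)=O (oxygen donor, regenerated by sodium periodate [Na+].[O-]I(=O)(=O)=O)
Why: Lemieux–Johnson cleavage should take the electron-richer monosubstituted alkene and leave the electron-poor, hindered iodoalkene.

Step 10
Reactants: 9 tert-butyl (2E,4E)-2-[(Bpin)methyl]-6-[(TBS-oxy)methyl]hepta-2,4,6-trienoate; 15 (3R,4E)-5-iodo-3-methyl-3-(TES-oxy)pent-4-enal
Product: 17 tert-butyl (3R,4R,6R,7E)-4-hydroxy-8-iodo-6-methyl-2-methylidene-3-{(1E)-3-[(TBS-oxy)methyl]buta-1,3-dien-1-yl}-6-(TES-oxy)oct-7-enoate, via pinacol borate 16 (not isolated)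
Conditions: (S)-TRIP [(S)-3,3'-bis(2,4,6-triisopropylphenyl)-1,1'-binaphthyl-2,2'-diyl hydrogen phosphate] (10 mol %), 4 Å molecular sieves, toluene, 0 °C to rt; then aqueous NaHCO3
Reagents that add atoms: none
Why: Chiral phosphoric acid-catalysed allylboration through a closed chair transition state: the C6 dienyl group of 9 is cis to CH2B and therefore axial, which gives the 7,8-syn adduct, while the catalyst antipode (expected to be S) directs the allyl group to the Si face of the aldehyde and so sets 8R and 7R independently of the remote C10 centre.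

Step 11
Reactants: 17 the homoallylic alcohol from step 10; 18 (R)-2-methylbutanoic acid
Product: 20 tert-butyl (3R,4R,6R,7E)-8-iodo-6-methyl-2-methylidene-4-{[(2R)-2-methylbutanoyl]oxy}-3-{(1E)-3-[(TBS-oxy)methyl]buta-1,3-dien-1-yl}-6-(TES-oxy)oct-7-enoate, via mixed anhydride 19 (not isolated)
Conditions: 18, 2,4,6-trichlorobenzoyl chloride, Et3N, THF, rt; then 17, DMAP, toluene, rt
Reagents that add atoms: 2,4,6-trichlorobenzoyl chloride O=C(Cl)c1c(Cl)cc(Cl)cc1Cl (acyl part carried only in 19)
Why: Yamaguchi esterification acylates the hindered secondary C8 alcohol through the mixed anhydride with retention at C8 and without passing through a ketene that would erase the α-stereocentre of the acid.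

Step 12
Reactants: 20 the C8 ester from step 11
Product: 22 (3R,4R,6R,7E)-8-iodo-6-methyl-2-methylidene-4-{[(2R)-2-methylbutanoyl]oxy}-3-{(1E)-3-[(TBS-oxy)methyl]buta-1,3-dien-1-yl}-6-(TES-oxy)oct-7-enoic acid, via trimethylsilyl ester 21 (not isolated)
Conditions: TMSOTf, 2,6-lutidine, CH2Cl2, 0 °C; then pH 5 aqueous buffer
Reagents that add atoms: trimethylsilyl triflate C[Si](C)(C)OS(=O)(=O)C(F)(F)F (silyl group carried only in 21)
Why: Silyl triflate-mediated cleavage of the tert-butyl ester (loss of 2-methylpropene from the O-silylated ester) should spare the silyl ethers, the secondary ester and the diene, and the silyl ester hydrolyses on work-up.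

Step 13
Reactants: 22 the diene acid from step 12
Product: 23 (4R,5R)-5-{(1Z)-3-acetoxy-2-[(TBS-oxy)methyl]prop-1-en-1-yl}-4-[(1R,3R,4E)-5-iodo-3-methyl-1-{[(2R)-2-methylbutanoyl]oxy}-3-(TES-oxy)pent-4-en-1-yl]-3-methylideneoxolan-2-one
Conditions: Pd(OAc)2 (10 mol %), p-benzoquinone (20 mol %), MnO2 (2 equiv), LiOAc (2 equiv), acetone–AcOH 4:1, rt
Reagents that add atoms: acetic acid CC(=O)O
Why: Divalent palladium coordinates the C5=C6 alkene of the s-trans diene and the C12 carboxylate adds to C6 anti to the metal, giving an η3-allylpalladium unit over C5–C4–C15 that acetate attacks at the unsubstituted terminus C15, after which the released zerovalent palladium is reoxidised by benzoquinone/MnO2. The closest known reaction type is the palladium-catalysed intramolecular 1,4-acyloxy-lactonisation (1,4-oxidation) of conjugated diene acids. The only ring closed is the five-membered lactone, by 5-exo-trig attack of oxygen on C6. The new stereocentre C6 is controlled by the resident C7 centre: acyloxypalladation is reversible in acetic acid, so the trans-4,5-disubstituted lactone, with the C5 and C8 branches on opposite faces, should accumulate. The C4=C5 geometry follows from the allyl intermediate, in which the C6 substituent on C5 sits syn to the central C3 branch, which places C6 cis to C3 and trans to C15 as in the target. The step needs carboxylate attack before intermolecular acetate attack (secured by the five-membered tether), 1,4- over 1,2-addition (secured by the primary terminus C15) and survival of the diene (secured by keeping benzoquinone catalytic so that cycloaddition is slow).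

Step 14
Reactants: 23 the lactone from step 13
Product: 24 (4R,5R)-5-[(1E)-3-acetoxy-2-(hydroxymethyl)prop-1-en-1-yl]-4-[(1R,3R,4E)-3-hydroxy-5-iodo-3-methyl-1-{[(2R)-2-methylbutanoyl]oxy}pent-4-en-1-yl]-3-methylideneoxolan-2-one
Conditions: HF·pyridine, pyridine, THF, 0 °C to rt
Reagents that add atoms: none
Why: Fluoride-mediated desilylation removes both silyl ethers under buffered, weakly acidic conditions that should not cause acetyl migration between the C15 and C3 oxygens or open the lactone.

Step 15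
Reactants: 24 the diol from step 14
Product: 25 (4R,5R)-5-[(1Z)-3-acetoxy-2-formylprop-1-en-1-yl]-4-[(1R,3R,4E)-3-hydroxy-5-iodo-3-methyl-1-{[(2R)-2-methylbutanoyl]oxy}pent-4-en-1-yl]-3-methylideneoxolan-2-one
Conditions: MnO2 (excess), CH2Cl2, rt
Reagents that add atoms: none
Why: Allylic oxidation with MnO2 takes only the primary allylic C3 alcohol, cannot touch the tertiary alcohol, and is neutral enough to keep the enal geometry (formyl cis to C6).

Step 16
Reactants: 25 the iodoalkene enal from step 15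
Product: 26 (1E,4Z,6R,7R,8R,10R)-15-acetoxy-3,10-dihydroxygermacra-1,4,11(13)-trien-12,6-olid-8-yl (2R)-2-methylbutanoate (mixture of C3 epimers)
Conditions: CrCl2 (10 equiv), NiCl2 (0.1 equiv), DMSO–THF, rt, slow addition of 25 to 2 mM
Reagents that add atoms: none
Why: Nozaki–Hiyama–Kishi reaction: nickel-catalysed formation of the alkenylchromium species with retention of the (E)-geometry and its intramolecular 1,2-addition to the enal under high dilution should close the ten-membered ring at C2–C3; the new C3 carbinol centre is not controlled and is removed in step 17.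

Step 17
Reactants: 26 the macrocyclic allylic alcohol from step 16
Product: 27 (1E,4Z,6R,7R,8R,10R)-15-acetoxy-10-hydroxy-3-oxogermacra-1,4,11(13)-trien-12,6-olid-8-yl (2R)-2-methylbutanoate
Conditions: Dess–Martin periodinane, NaHCO3, CH2Cl2, 0 °C
Reagents that add atoms: none
Why: Dess–Martin oxidation of the bis-allylic secondary alcohol gives the cross-conjugated dienone and erases the C3 stereocentre, while the tertiary alcohol cannot be oxidised.

Step 18
Reactants: 27 the C15 acetate from step 17
Product: 28 (1E,4Z,6R,7R,8R,10R)-10,15-dihydroxy-3-oxogermacra-1,4,11(13)-trien-12,6-olid-8-yl (2R)-2-methylbutanoate (target)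
Conditions: immobilised lipase B from Candida antarctica, pH 7 phosphate buffer–acetone, 30 °C
Reagents that add atoms: none
Why: Lipase-catalysed ester hydrolysis should select the unhindered primary allylic acetate over the α-branched secondary ester and the lactone, and avoids alkoxide bases that would add to the α-methylene lactone or the dienone.

Compound list
1 | 2-bromoprop-2-en-1-ol | C=C(Br)CO | starting material
2 | tert-butyl[(2-bromoprop-2-en-1-yl)oxy]dimethylsilane | C=C(Br)CO[Si](C)(C)C(C)(C)C | intermediate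
3 | acrolein diethyl acetal | C=CC(OCC)OCC | starting material
4 | tert-butyl{[(3E)-5,5-diethoxy-2-methylidenepent-3-en-1-yl]oxy}dimethylsilane | CCOC(OCC)/C=C/C(=C)CO[Si](C)(C)C(C)(C)C | intermediate
5 | (2E)-4-[(TBS-oxy)methyl]penta-2,4-dienal | O=C/C=C/C(=C)CO[Si](C)(C)C(C)(C)C | intermediate
6 | tert-butyl acrylate | C=CC(=O)OC(C)(C)C | starting material
7 | tert-butyl (4E)-3-hydroxy-2-methylidene-6-[(TBS-oxy)methyl]hepta-4,6-dienoate (racemic) | C=C(C(=O)OC(C)(C)C)C(O)/C=C/C(=C)CO[Si](C)(C)C(C)(C)C | intermediate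
8 | tert-butyl (4E)-3-acetoxy-2-methylidene-6-[(TBS-oxy)methyl]hepta-4,6-dienoate (racemic) | C=C(C(=O)OC(C)(C)C)C(OC(C)=O)/C=C/C(=C)CO[Si](C)(C)C(C)(C)C | intermediate
9 | tert-butyl (2E,4E)-2-[(Bpin)methyl]-6-[(TBS-oxy)methyl]hepta-2,4,6-trienoate (CH2B cis to C6) | CC1(C)OB(OC1(C)C)C/C(=C\C=C\C(=C)CO[Si](C)(C)C(C)(C)C)C(=O)OC(C)(C)C | intermediate
10 | (S)-2-methylglycidol, [(2S)-2-methyloxiran-2-yl]methanol | C[C@]1(CO)CO1 | starting material
11 | (2R)-2-methylpent-4-ene-1,2-diol | OC[C@](C)(O)CC=C | intermediate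
12 | (2R)-2-methyl-1,2-bis(TES-oxy)pent-4-ene | CC[Si](CC)(CC)OC[C@](C)(O[Si](CC)(CC)CC)CC=C | intermediate
13 | (2R)-2-methyl-2-(TES-oxy)pent-4-enal | O=C[C@](C)(O[Si](CC)(CC)CC)CC=C | intermediate
14 | (1E,3R)-1-iodo-3-methyl-3-(TES-oxy)hexa-1,5-diene | I/C=C/[C@](C)(O[Si](CC)(CC)CC)CC=C | intermediate
15 | (3R,4E)-5-iodo-3-methyl-3-(TES-oxy)pent-4-enal | I/C=C/[C@](C)(O[Si](CC)(CC)CC)CC=O | intermediate
16 | O4-Bpin borate of 17 | C=C(C(=O)OC(C)(C)C)[C@@H](/C=C/C(=C)CO[Si](C)(C)C(C)(C)C)[C@H](OB1OC(C)(C)C(C)(C)O1)C[C@@](C)(O[Si](CC)(CC)CC)/C=C/I | intermediate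
17 | tert-butyl (3R,4R,6R,7E)-4-hydroxy-8-iodo-6-methyl-2-methylidene-3-{(1E)-3-[(TBS-oxy)methyl]buta-1,3-dien-1-yl}-6-(TES-oxy)oct-7-enoate (7R,8R,10R in germacrane numbers) | C=C(C(=O)OC(C)(C)C)[C@@H](/C=C/C(=C)CO[Si](C)(C)C(C)(C)C)[C@H](O)C[C@@](C)(O[Si](CC)(CC)CC)/C=C/I | intermediate
18 | (R)-2-methylbutanoic acid | CC[C@@H](C)C(=O)O | starting material
19 | (2R)-2-methylbutanoic 2,4,6-trichlorobenzoic anhydride | CC[C@@H](C)C(=O)OC(=O)c1c(Cl)cc(Cl)cc1Cl | intermediate
20 | tert-butyl (3R,4R,6R,7E)-8-iodo-6-methyl-2-methylidene-4-{[(2R)-2-methylbutanoyl]oxy}-3-{(1E)-3-[(TBS-oxy)methyl]buta-1,3-dien-1-yl}-6-(TES-oxy)oct-7-enoate | C=C(C(=O)OC(C)(C)C)[C@@H](/C=C/C(=C)CO[Si](C)(C)C(C)(C)C)[C@H](OC(=O)[C@H](C)CC)C[C@@](C)(O[Si](CC)(CC)CC)/C=C/I | intermediate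
21 | trimethylsilyl ester of 22 | C=C(C(=O)O[Si](C)(C)C)[C@@H](/C=C/C(=C)CO[Si](C)(C)C(C)(C)C)[C@H](OC(=O)[C@H](C)CC)C[C@@](C)(O[Si](CC)(CC)CC)/C=C/I | intermediate
22 | (3R,4R,6R,7E)-8-iodo-6-methyl-2-methylidene-4-{[(2R)-2-methylbutanoyl]oxy}-3-{(1E)-3-[(TBS-oxy)methyl]buta-1,3-dien-1-yl}-6-(TES-oxy)oct-7-enoic acid | C=C(C(=O)O)[C@@H](/C=C/C(=C)CO[Si](C)(C)C(C)(C)C)[C@H](OC(=O)[C@H](C)CC)C[C@@](C)(O[Si](CC)(CC)CC)/C=C/I | intermediate
23 | (4R,5R)-5-{(1Z)-3-acetoxy-2-[(TBS-oxy)methyl]prop-1-en-1-yl}-4-[(1R,3R,4E)-5-iodo-3-methyl-1-{[(2R)-2-methylbutanoyl]oxy}-3-(TES-oxy)pent-4-en-1-yl]-3-methylideneoxolan-2-one (trans lactone; C6 cis to C3) | C=C1C(=O)O[C@H](/C=C(/COC(C)=O)CO[Si](C)(C)C(C)(C)C)[C@H]1[C@H](OC(=O)[C@H](C)CC)C[C@@](C)(O[Si](CC)(CC)CC)/C=C/I | intermediate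
24 | (4R,5R)-5-[(1E)-3-acetoxy-2-(hydroxymethyl)prop-1-en-1-yl]-4-[(1R,3R,4E)-3-hydroxy-5-iodo-3-methyl-1-{[(2R)-2-methylbutanoyl]oxy}pent-4-en-1-yl]-3-methylideneoxolan-2-one | C=C1C(=O)O[C@H](/C=C(/COC(C)=O)CO)[C@H]1[C@H](OC(=O)[C@H](C)CC)C[C@@](C)(O)/C=C/I | intermediate
25 | (4R,5R)-5-[(1Z)-3-acetoxy-2-formylprop-1-en-1-yl]-4-[(1R,3R,4E)-3-hydroxy-5-iodo-3-methyl-1-{[(2R)-2-methylbutanoyl]oxy}pent-4-en-1-yl]-3-methylideneoxolan-2-one | C=C1C(=O)O[C@H](/C=C(/COC(C)=O)C=O)[C@H]1[C@H](OC(=O)[C@H](C)CC)C[C@@](C)(O)/C=C/I | intermediate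
26 | (1E,4Z,6R,7R,8R,10R)-15-acetoxy-3,10-dihydroxygermacra-1,4,11(13)-trien-12,6-olid-8-yl (2R)-2-methylbutanoate, C3 epimers | C=C1C(=O)O[C@@H]2/C=C(/COC(C)=O)C(O)/C=C/[C@](C)(O)C[C@@H](OC(=O)[C@H](C)CC)[C@@H]12 | intermediate
27 | (1E,4Z,6R,7R,8R,10R)-15-acetoxy-10-hydroxy-3-oxogermacra-1,4,11(13)-trien-12,6-olid-8-yl (2R)-2-methylbutanoate | C=C1C(=O)O[C@@H]2/C=C(/COC(C)=O)C(=O)/C=C/[C@](C)(O)C[C@@H](OC(=O)[C@H](C)CC)[C@@H]12 | intermediate
28 | (1E,4Z,6R,7R,8R,10R)-10,15-dihydroxy-3-oxogermacra-1,4,11(13)-trien-12,6-olid-8-yl (2R)-2-methylbutanoate | C=C1C(=O)O[C@@H]2/C=C(/CO)C(=O)/C=C/[C@](C)(O)C[C@@H](OC(=O)[C@H](C)CC)[C@@H]12 | target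

Total step count: 18 steps.
Longest linear sequence: 14 steps (from 10 through steps 5–9 and 10–18).

Steps most likely to fail

Step 13 (key step). The acyloxypalladation may be kinetically controlled and deliver the cis-lactone (poor facial selectivity at C6), or the diene may be consumed by cycloaddition or alkene migration before cyclisation. The fallback sets out from 22 and comes back at 24, so it also replaces step 14. HF·pyridine would first remove both silyl groups to give (3R,4R,6R,7E)-4-{[(2R)-2-methylbutanoyl]oxy}-6-hydroxy-3-[(1E)-3-(hydroxymethyl)buta-1,3-dien-1-yl]-8-iodo-6-methyl-2-methylideneoct-7-enoic acid F2. Iodolactonisation with iodine in acetonitrile without base, run under equilibrating conditions that favour trans-4,5-disubstituted γ-lactones thermodynamically, should then give the allylic iodide (4R,5R)-5-[3-iodo-2-(hydroxymethyl)prop-1-en-1-yl]-lactone F3 (otherwise as 24), which still closes the lactone at O–C6. Displacement of the primary allylic iodide with AgOAc in AcOH would give 24; if both C4=C5 isomers form they would be separated at that stage.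

Step 10. The ester-substituted allylboronate may be too unreactive under phosphoric acid catalysis, or the catalyst may not control the aldehyde face (poor facial selectivity relative to C10). The fallback sets out from 7, isolated by leaving out the acetylation in step 3, and comes back at 17. PBr3 in Et2O at −10 °C should convert 7 with allylic transposition into tert-butyl (2Z,4E)-2-(bromomethyl)-6-[(TBS-oxy)methyl]hepta-2,4,6-trienoate F1. An indium-mediated Barbier allylation of 15 with F1 (indium powder, THF–H2O, rt) should proceed through the ester-chelated allylindium in a chair transition state and give the same 7,8-syn relationship. The aldehyde face is then not controlled, so 17 would be separated by chromatography from its (7S,8S) diastereomer.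

Step 16. Closure of the strained ten-membered ring may lose to oligomerisation or to reduction of the iodoalkene, and the chromium alkoxide may allow acetyl migration from O15 to O3. The fallback sets out from 25 and comes back at 27, so it also replaces step 17. Pinnick oxidation (NaClO2, NaH2PO4, 2-methylbut-2-ene, tBuOH–H2O) would give the (Z)-2-(acetoxymethyl)acrylic acid F4, and 2,2'-dipyridyl disulfide with PPh3 would turn it into the S-(pyridin-2-yl) thioester F5. Nickel-catalysed reductive coupling of the thioester with the iodoalkene under high dilution (NiBr2·diglyme, 4,4'-di-tert-butyl-2,2'-bipyridine, Cp2ZrCl2, Zn dust, 1,3-dimethyl-2-imidazolidinone) should then form the C2–C3 bond at the ketone oxidation level and give 27 directly, with no alkoxide intermediate.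

Further compounds
F1 | step 10 | tert-butyl (2Z,4E)-2-(bromomethyl)-6-[(TBS-oxy)methyl]hepta-2,4,6-trienoate | BrC/C(=C\C=C\C(=C)CO[Si](C)(C)C(C)(C)C)C(=O)OC(C)(C)C
F2 | step 13 | (3R,4R,6R,7E)-4-{[(2R)-2-methylbutanoyl]oxy}-6-hydroxy-3-[(1E)-3-(hydroxymethyl)buta-1,3-dien-1-yl]-8-iodo-6-methyl-2-methylideneoct-7-enoic acid | C=C(C(=O)O)[C@@H](/C=C/C(=C)CO)[C@H](OC(=O)[C@H](C)CC)C[C@@](C)(O)/C=C/I
F3 | step 13 | (4R,5R)-5-[(1E)-3-iodo-2-(hydroxymethyl)prop-1-en-1-yl]-4-[(1R,3R,4E)-3-hydroxy-5-iodo-3-methyl-1-{[(2R)-2-methylbutanoyl]oxy}pent-4-en-1-yl]-3-methylideneoxolan-2-one | C=C1C(=O)O[C@H](/C=C(/CI)CO)[C@H]1[C@H](OC(=O)[C@H](C)CC)C[C@@](C)(O)/C=C/I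
F4 | step 16 | (2Z)-2-(acetoxymethyl)-3-{(2R,3R)-3-[(1R,3R,4E)-3-hydroxy-5-iodo-3-methyl-1-{[(2R)-2-methylbutanoyl]oxy}pent-4-en-1-yl]-4-methylidene-5-oxooxolan-2-yl}prop-2-enoic acid | C=C1C(=O)O[C@H](/C=C(/COC(C)=O)C(=O)O)[C@H]1[C@H](OC(=O)[C@H](C)CC)C[C@@](C)(O)/C=C/I
F5 | step 16 | S-(pyridin-2-yl) thioester of F4 | C=C1C(=O)O[C@H](/C=C(/COC(C)=O)C(=O)Sc2ccccn2)[C@H]1[C@H](OC(=O)[C@H](C)CC)C[C@@](C)(O)/C=C/I
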